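**Strategy.** The diester is cut at both ester C–O bonds into malonic acid and two copies of (5S,9S,10S)-labda-7,13E-dien-15-ol. Everything rests on unzipping that alcohol at C9–C10 (ring B) and C4–C5 (ring A) to acyclic, achiral all-E geranylgeranyl diphosphate. A class II diterpene cyclase protonates the terminal alkene, closes ring A and then ring B, and takes a proton from C7 of the C8 cation. One operation therefore sets C5, C9 and C10 and places the C7=C8 alkene. The feature exploited is the head-to-tail isoprenoid pattern still legible in ring B: quaternary C10 (CH3), C9–H carrying the untouched C11–C15 allylic chain, and the trisubstituted C7=C8(CH3) alkene.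

Key step: step 2

Remarks on the chemistry (assumptions):
- Labdane numbering is used for all compounds, including the acyclic ones. C15 is the CH2O carbon, and the alkenes of 1–3 are C13=C14, C8=C9, C5=C10 and C3=C4.
- Phosphates and diphosphates are drawn as free acids but handled as ammonium salts.
- The cyclase is a catalyst obtained by routine expression of a synthetic gene in E. coli.
- Compound 3 is sold only in analytical amounts and is therefore made from 1.

**Step 1**
Reactants: 1 (2E,6E,10E)-geranylgeraniol
Product: 3 (2E,6E,10E)-geranylgeranyl diphosphate, via geranylgeranyl monophosphate 2 (not isolated)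
Conditions: CCl3CN, (Et3NH)2HPO4 (added in portions), MeCN, 37 °C; then SiO2, iPrOH/conc. NH4OH/H2O
Reagents that add atoms: bis(triethylammonium) hydrogen phosphate, CC[NH+](CC)CC.CC[NH+](CC)CC.OP(=O)([O-])[O-]
Why: Trichloroacetonitrile-promoted phosphorylation (Cramer-type condensation): CCl3CN turns phosphate into an imidoyl phosphate that phosphorylates first the primary allylic OH and then the monophosphate 2 at oxygen, so the C15–O bond is never broken, the three E-alkenes keep their geometry, and no stereocentre is involved.

**Step 2**
Reactants: 3 (2E,6E,10E)-geranylgeranyl diphosphate
Product: 5 (5S,9S,10S)-labda-7,13E-dien-15-ol, via labda-7,13E-dien-15-yl diphosphate 4 (not isolated)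
Conditions: recombinant class II diterpene cyclase (labda-7,13E-dienyl diphosphate synthase, normal series), HEPES pH 7.4, MgCl2 (0.1 mM), DTT, 10% glycerol, 3 fed in portions, 30 °C; then alkaline phosphatase, pH 8.5, 37 °C; hexane extraction
Reagents that add atoms: none
Why: This is a class II terpene cyclase reaction, a protonation-initiated cationic polyene bicyclisation of the type run by copalyl diphosphate synthases: the central aspartic acid of the DXDD motif protonates C3 of the distal C3=C4 alkene while the allylic diphosphate stays un-ionised, the C5=C10 alkene attacks C4 to close ring A (C4–C5 bond, 6-endo-trig), and the C8=C9 alkene attacks the resulting C10 cation to close ring B last (C9–C10 bond, 6-endo-trig), leaving the labda-13E-en-8-yl cation. An active-site base then removes a proton from C7, which gives the endocyclic C7=C8 alkene of 4. The relative configuration follows from anti addition across the two E-alkenes in a chair–chair fold (trans ring fusion with 5α-H and 10β-CH3, 9α-H with an equatorial 9β side chain), and the absolute sense (5S,9S,10S) is imposed by the normal-series active-site contour, which binds only one of the two enantiomeric folds of achiral 3. The step needs attack at the distal alkene rather than ionisation of the diphosphate, arrest after two rings, and loss of H-7 rather than H-17 or a 9→8 hydride shift; these are secured respectively by low Mg2+ and the absence of a class I site, by anchoring of the diphosphate-bearing C13=C14 alkene away from C8, and by the position of the catalytic base. Alkaline phosphatase, added only after full conversion so that it cannot consume 3, cleaves the P–O bonds and leaves C15–O intact, so the E-allylic alcohol 5 should be released without allylic transposition.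

**Step 3**
Reactants: 5 (5S,9S,10S)-labda-7,13E-dien-15-ol (2 equiv); 6 malonic acid
Product: 8 bis[(5S,9S,10S)-labda-7,13E-dien-15-yl] malonate, via labdadienyl hydrogen malonate 7 (not isolated)
Conditions: DCC, DMAP (cat.), CH2Cl2, 0 °C → rt
Reagents that add atoms: none
Why: Steglich esterification: DCC/DMAP activates each carboxyl group of 6 in turn as O-acylisourea/acylpyridinium under neutral conditions that neither ionise the allylic alcohol nor move the C7=C8 alkene, no stereocentre is touched, and two identical enantiopure halves can give only one diastereomer.

**Compound list**
1 | (2E,6E,10E)-geranylgeraniol | CC(C)=CCC/C(C)=C/CC/C(C)=C/CC/C(C)=C/CO | starting material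
2 | (2E,6E,10E)-geranylgeranyl monophosphate | CC(C)=CCC/C(C)=C/CC/C(C)=C/CC/C(C)=C/COP(=O)(O)O | intermediate
3 | (2E,6E,10E)-geranylgeranyl diphosphate | CC(C)=CCC/C(C)=C/CC/C(C)=C/CC/C(C)=C/COP(=O)(O)OP(=O)(O)O | intermediate
4 | (5S,9S,10S)-labda-7,13E-dien-15-yl diphosphate | CC1=CC[C@H]2C(C)(C)CCC[C@]2(C)[C@H]1CC/C(C)=C/COP(=O)(O)OP(=O)(O)O | intermediate
5 | (5S,9S,10S)-labda-7,13E-dien-15-ol | CC1=CC[C@H]2C(C)(C)CCC[C@]2(C)[C@H]1CC/C(C)=C/CO | intermediate
6 | malonic acid | OC(=O)CC(=O)O | starting material
7 | (5S,9S,10S)-labda-7,13E-dien-15-yl hydrogen malonate | CC1=CC[C@H]2C(C)(C)CCC[C@]2(C)[C@H]1CC/C(C)=C/COC(=O)CC(=O)O | intermediate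
8 | bis[(5S,9S,10S)-labda-7,13E-dien-15-yl] malonate (CNP0113044.1) | CC1=CC[C@H]2C(C)(C)CCC[C@]2(C)[C@H]1CC/C(C)=C/COC(=O)CC(=O)OC/C=C(\C)CC[C@H]1C(C)=CC[C@H]2C(C)(C)CCC[C@]12C | target

Total step count: 3. Longest linear sequence: 3 (1 → 3 → 5 → 8).

**Steps most likely to fail**

**Step 2.**
- Risk: turnover may stall at preparative concentration through combined substrate/Mg2+ inhibition and aggregation of the amphiphilic diphosphate. The allylic diphosphate may also solvolyse in the buffer, or the final proton loss may leak to other positions.
- Fallback: the regiochemical task is taken away from the enzyme. Setting out from 3, a (+)-copalyl diphosphate synthase would be used. This is a class II cyclase of the same normal series and one of the best-behaved members of the family. It would close the same two rings in the same order but end by loss of a C17 proton, giving (+)-copalyl diphosphate F1.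
- Alkaline phosphatase would then release (+)-copalol F2.
- A cobalt–salen/PhSiH3 hydrogen-atom-transfer alkene isomerisation (benzene, rt) addresses 1,1-disubstituted alkenes in preference to trisubstituted ones. It should move the exocyclic C8=C17 alkene into ring B as C7=C8 through the C8 radical, which loses the accessible H-7. The route is rejoined at 5.

**Step 1.**
- Risk: the phosphorylation is statistical, so under- and over-phosphorylation compete. The allylic diphosphate may also hydrolyse during chromatography.
- Fallback: the bond made is changed from P–O to C–O. Setting out from 1, Corey–Kim-type chlorination (NCS, Me2S, CH2Cl2, −30 → 0 °C) would give (2E,6E,10E)-geranylgeranyl chloride F3.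
- SN2 displacement with tris(tetrabutylammonium) hydrogen diphosphate in MeCN installs the intact diphosphate in one event. Exchange to the ammonium form and cellulose chromatography follow, and the route is rejoined at 3.

**Step 3.**
- Risk: doubly activated malonic acid may decarboxylate or collapse to ketene-derived material. O→N acyl migration may also arrest the esterification at the mono-ester stage.
- Fallback: the two ester bonds are made one at a time. Setting out from 5, heating with Meldrum's acid (toluene, 110 °C) opens the dioxanedione by alcoholysis and would give the half ester 7, now isolated, without any coupling agent.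
- Only one carboxyl group then has to be activated (EDC·HCl, DMAP, CH2Cl2, 0 °C) towards a second equivalent of 5. The route is rejoined at 8.

**Further compounds**
F1 | step 2 | (+)-copalyl diphosphate, (5S,9S,10S)-labda-8(17),13E-dien-15-yl diphosphate | C=C1CC[C@H]2C(C)(C)CCC[C@]2(C)[C@H]1CC/C(C)=C/COP(=O)(O)OP(=O)(O)O
F2 | step 2 | (+)-copalol, (5S,9S,10S)-labda-8(17),13E-dien-15-ol | C=C1CC[C@H]2C(C)(C)CCC[C@]2(C)[C@H]1CC/C(C)=C/CO
F3 | step 1 | (2E,6E,10E)-geranylgeranyl chloride | CC(C)=CCC/C(C)=C/CC/C(C)=C/CC/C(C)=C/CCl
F0 | step 3 | none | none
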